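Thursday's run, the very flask now asked about, had been followed to 3.00 h when the meeting opened, and its left-handed product stood at 17.6%.

all flasks: left-handed substrate 20 mM; right-handed substrate 20 mM; gas 4.1 mM (held); free catalyst 0.5 mol%; racemization catalyst 0.15 mol%

| flask | remark | time |
|---|---|---|
| Thursday's | the very flask that is asked about, followed so far |  |
| flask |  | 10 h |

- Thursday's (time / h: left-handed product / %): 0.250: 0.4; 0.333: 1.3; 0.500: 1.9; 0.833: 4.4; 1.33: 8.4; 2.00: 12.3; 3.00: 17.6

(readings scatter by 0.5 percentage points)

- free catalyst is single-handed; left-handed substrate and right-handed substrate are mirror images of each other, charged as a racemate, each of them at the stated concentration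
- the numbers in the tables scatter with a standard deviation of 0.5 percentage points
- at the start none of the gas is in solution
- reagent is what gas becomes in solution

- the left-handed product standing at 10 h, as a percentage of the left-handed substrate and right-handed substrate together charged
- concentration of reagent in solution at 10 h, in percent of saturation

The author of the forecast put the left-handed product at 42% and the reagent at 96% of saturation, and said of the curve: “Racemization therefore looks slow but is not excluded”.

The minute-taker, reckoning on his own account, differed. He took the readings from 1.33 h to 3.00 h and drew one number from them, 2.20 mM h⁻¹. This is the running rate, the left-handed product gained per hour over the late readings. He proposed to treat the curve as a straight line and to carry the running rate forward from the last reading. That gave 56.2% at 10 h, which is more than the 50.0% of the charge that was left-handed, so his figure requires right-handed substrate to keep turning into left-handed. Of the reagent he said it should stand below saturation, and he offered no figure. The meeting did not agree.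

The flask gives 54.4% of left-handed product, with reagent at 62.4% of saturation. At 10.0 h, left-handed and right-handed substrate stand level at 13.0% and 13.2%, beside 19.5% of right-handed product.

    reagent + free catalyst + left-handed substrate → free catalyst + left-handed product (k = 1.10 × 10⁶ M⁻² h⁻¹)
    reagent + free catalyst + right-handed substrate → free catalyst + right-handed product (k = 3.90 × 10⁵ M⁻² h⁻¹)
    left-handed substrate + racemization catalyst ⇌ right-handed substrate + racemization catalyst, rate k3*[racemization catalyst]*[left-handed substrate] forward; the back reaction follows from the equilibrium constant (k = 2.10 × 10⁵ M⁻¹ h⁻¹)
    gas ⇌ reagent, rate k4*(csat - [reagent]) (kL = 1.40 h⁻¹)

The running rate had given 56.2% for this flask, 1.8 percentage points above it. Carried from the last reading to 6.0 h, it gives 34.1%, and the neighbouring flask read at that time holds 36.3%.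

The earlier runs and the new flask come from a simulation from invented constants.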